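Everything rests on cutting the furan ring of the styryl-bearing dihydrobenzofuran (benzofuran numbering; ring A is its benzo ring) at O1–C7a and C3–C3a. Ring A enters as a 3-methoxyaryne and O1–C2–C3 as an enantiopure trans-diaryl oxirane; in one operation the aryne inserts into the benzylic C3–O bond, closing the furan ring and setting C3 trans to C2. The step exploits the C4 oxygen beside C3a, which steers the aryne, and the meta-dioxygenated aryl on C3; the C2 aryl ring is temporarily made electron-poor with sulfonates so that only C3–O ionises. That ring, re-armed as a silyl triflate, then inserts into a second oxirane.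

Key step: step 8

Remark: compounds 1, 5, 8, 10 and 21 and both antipodes of the Shi ketone are taken as purchasable; the D-fructose-derived ketone is assumed to give (R,R)-oxiranes from trans-stilbenes, so the L-series ketone is used for the (S,S)-oxiranes needed here.
Abbreviation used in names: DBF = (2R,3R)-3-(3,5-dimethoxyphenyl)-4-methoxy-6-[(E)-4-methoxystyryl]-2,3-dihydrobenzofuran-2-yl. Primed atoms belong to the middle benzene ring, double-primed atoms to the second oxirane unit.

Step 1
Reactants: 1 2-bromoresorcinol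
Product: 2 3-bromo-2,4-dihydroxybenzaldehyde
Conditions: POCl3, DMF, MeCN, 0 → 25 °C; then H2O, 50 °C
Reagents that add atoms: N,N-dimethylformamide CN(C)C=O; water O
Why: Vilsmeier–Haack formylation, in which the chloroiminium ion can only attack the two equivalent positions that are ortho to one hydroxyl and para to the other.

Step 2
Reactants: 2 3-bromo-2,4-dihydroxybenzaldehyde
Product: 3 2-bromo-4-formyl-3-hydroxyphenyl trifluoromethanesulfonate
Conditions: Tf2O (1.05 equiv), pyridine, CH2Cl2, −78 → 0 °C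
Reagents that add atoms: trifluoromethanesulfonic anhydride O=S(=O)(OS(=O)(=O)C(F)(F)F)C(F)(F)F
Why: Chemoselective O-sulfonylation, since the 2-hydroxyl is hydrogen-bonded to the aldehyde and flanked on both sides, so one equivalent of anhydride should react at the 4-hydroxyl.

Step 3
Reactants: 3 2-bromo-4-formyl-3-hydroxyphenyl trifluoromethanesulfonate
Product: 4 3-bromo-2-(tosyloxy)-4-(triflyloxy)benzaldehyde
Conditions: TsCl, Et3N, DMAP (cat.), CH2Cl2, 0 → 25 °C
Reagents that add atoms: 4-toluenesulfonyl chloride Cc1ccc(S(=O)(=O)Cl)cc1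
Why: DMAP-catalysed O-tosylation of the remaining hindered phenol, giving a ring whose two oxygens are both electron-poor but can later be freed one at a time.

Step 4
Reactants: 4 3-bromo-2-(tosyloxy)-4-(triflyloxy)benzaldehyde; 5 diethyl (3,5-dimethoxybenzyl)phosphonate
Product: 6 (E)-2-bromo-6-(3,5-dimethoxystyryl)-3-(triflyloxy)phenyl 4-methylbenzenesulfonate
Conditions: NaH, THF, 0 → 25 °C
Reagents that add atoms: none
Why: Horner–Wadsworth–Emmons olefination with a benzylic phosphonate should give the E-stilbene, and the aryl sulfonates tolerate the preformed phosphonate anion at this temperature.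

Step 5
Reactants: 6 (E)-2-bromo-6-(3,5-dimethoxystyryl)-3-(triflyloxy)phenyl 4-methylbenzenesulfonate
Product: 7 (2S,3S)-2-[3-bromo-2-(tosyloxy)-4-(triflyloxy)phenyl]-3-(3,5-dimethoxyphenyl)oxirane
Conditions: L-fructose-derived Shi ketone (0.3 equiv), Oxone (2KHSO5·KHSO4·K2SO4), K2CO3, Bu4NHSO4, MeCN/dimethoxymethane/aq. Na2B4O7 buffer, 0 °C
Reagents that add atoms: potassium peroxymonosulfate [K+].[O-]S(=O)(=O)OO
Why: Shi asymmetric epoxidation, in which the chiral dioxirane attacks the trans-alkene through the spiro transition state on the face opposite to that chosen by the D-series ketone, setting both oxirane carbons S.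

Step 6
Reactants: 8 3-methoxy-2-(trimethylsilyl)phenyl trifluoromethanesulfonate
Product: 9 3-methoxy-5-(4,4,5,5-tetramethyl-1,3,2-dioxaborolan-2-yl)-2-(trimethylsilyl)phenyl trifluoromethanesulfonate
Conditions: [Ir(OMe)(cod)]2 (1.5 mol%), 4,4'-di-tert-butyl-2,2'-bipyridine, B2pin2, THF, 60 °C
Reagents that add atoms: bis(pinacolato)diboron CC1(C)OB(B2OC(C)(C)C(C)(C)O2)OC1(C)C
Why: Iridium-catalysed C–H borylation is sterically governed, and C5 is the only ring C–H without an ortho substituent, while the silyl triflate is untouched in the absence of fluoride.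

Step 7
Reactants: 9 3-methoxy-5-(pinacolatoboryl)-2-(trimethylsilyl)phenyl trifluoromethanesulfonate; 10 (E)-1-(2-bromovinyl)-4-methoxybenzene
Product: 11 (E)-3-methoxy-5-(4-methoxystyryl)-2-(trimethylsilyl)phenyl trifluoromethanesulfonate
Conditions: Pd(PPh3)4 (5 mol%), K3PO4, 1,4-dioxane/H2O, 50 °C
Reagents that add atoms: none
Why: Suzuki–Miyaura coupling, in which the alkenyl bromide adds to zerovalent palladium far faster than the hindered aryl triflate and the E geometry is retained.

Step 8
Reactants: 7 (2S,3S)-2-[3-bromo-2-(tosyloxy)-4-(triflyloxy)phenyl]-3-(3,5-dimethoxyphenyl)oxirane; 11 (E)-3-methoxy-5-(4-methoxystyryl)-2-(trimethylsilyl)phenyl trifluoromethanesulfonate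
Product: 14 2-bromo-6-(DBF)-3-(triflyloxy)phenyl 4-methylbenzenesulfonate, via aryne 12 (not isolated), via oxiranium zwitterion 13 (not isolated)
Conditions: CsF (4 equiv), MeCN, 25 °C; 11 (1.6 equiv) added slowly
Reagents that add atoms: none
Why: Fluoride converts 11 into 3-methoxyaryne 12, and the oxirane oxygen of 7 adds to the aryne carbon meta to OMe (the distorted, more electrophilic terminus, leaving the carbanion ortho to the inductively stabilising OMe), which fixes O1 on C7a and the carbanion on C3a in zwitterion 13. The O-aryl oxiranium of 13 then ionises at its benzylic C3–O bond and the neighbouring carbanion captures C3, so the net result is insertion of the aryne into a C–O sigma bond of the oxirane; the closest known reaction is the formal insertion of benzyne, generated from an ortho-silylaryl triflate with CsF, into the benzylic C–O bond of styrene oxide to give a 3-aryl-2,3-dihydrobenzofuran. The furan ring is closed by this intramolecular ion-pair collapse onto a benzylic cation, a five-membered ring made by bonding C3a to C3 while O1–C2 is kept. C2 is never broken and keeps the configuration set in step 5, and C3 should be set trans to the C2 aryl group because the carbanion is delivered to the face that the tethered oxygen has just left (least motion) and because the trans ring is the less strained one. The step needs two selectivities: the aryne regiochemistry, secured by the methoxy group on what becomes C4, and the choice of the C–O bond that breaks, secured by the triflate, tosylate and bromine on the C2 aryl ring, which make a cation at C2 far less favourable than one next to the 3,5-dimethoxyphenyl ring. Addition of the aryne to the stilbene alkene should be slow relative to trapping by the oxirane, which is kept in excess over the aryne by the slow addition of 11.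

Step 9
Reactants: 14 2-bromo-6-(DBF)-3-(triflyloxy)phenyl 4-methylbenzenesulfonate
Product: 16 2-bromo-6-(DBF)-3-methoxyphenyl 4-methylbenzenesulfonate, via phenol 15 (not isolated)
Conditions: Et4NOH (aq.), 1,4-dioxane, 25 °C; then MeI, 25 °C
Reagents that add atoms: iodomethane CI
Why: Hydroxide attacks the sulfur of the aryl triflate much faster than that of the hindered tosylate, and Williamson methylation of the phenoxide in the same flask swaps the acceptor needed in step 8 for the ether that will direct the later aryne.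

Step 10
Reactants: 16 2-bromo-6-(DBF)-3-methoxyphenyl 4-methylbenzenesulfonate
Product: 17 2-bromo-6-(DBF)-3-methoxyphenol
Conditions: KOH, MeOH/THF, 65 °C; then aq. NH4Cl
Reagents that add atoms: none
Why: Saponification of the aryl tosylate by attack at sulfur, with no other base-labile group left in the molecule.

Step 11
Reactants: 17 2-bromo-6-(DBF)-3-methoxyphenol
Product: 20 6-(DBF)-3-methoxy-2-(trimethylsilyl)phenyl trifluoromethanesulfonate, via silyl ether 18 (not isolated), via lithium phenoxide 19 (not isolated)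
Conditions: (Me3Si)2NH, THF, 65 °C, then evaporate; n-BuLi (1.05 equiv), THF, −100 → −78 °C; Tf2O, −78 → 0 °C
Reagents that add atoms: hexamethyldisilazane C[Si](C)(C)N[Si](C)(C)C; trifluoromethanesulfonic anhydride O=S(=O)(OS(=O)(=O)C(F)(F)F)C(F)(F)F
Why: O-silylation, bromine–lithium exchange and retro-Brook migration of silicon from oxygen to carbon give a phenoxide that is triflated, the standard route to ortho-silylaryl triflates, and the exchange at −100 °C should outrun addition to the stilbene or benzylic deprotonation.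

Step 12
Reactants: 21 2,4-dihydroxybenzaldehyde
Product: 22 4-formyl-1,3-phenylene bis(trifluoromethanesulfonate)
Conditions: Tf2O (2.3 equiv), pyridine, CH2Cl2, −20 → 25 °C
Reagents that add atoms: trifluoromethanesulfonic anhydride O=S(=O)(OS(=O)(=O)C(F)(F)F)C(F)(F)F
Why: Exhaustive O-triflation turns the 2,4-dioxygenated ring into an electron-poor ring that cannot stabilise a benzylic cation.

Step 13
Reactants: 22 4-formyl-1,3-phenylene bis(trifluoromethanesulfonate); 5 diethyl (3,5-dimethoxybenzyl)phosphonate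
Product: 23 (E)-4-(3,5-dimethoxystyryl)-1,3-phenylene bis(trifluoromethanesulfonate)
Conditions: NaH, THF, 0 → 25 °C
Reagents that add atoms: none
Why: Horner–Wadsworth–Emmons olefination, E-selective as in step 4.

Step 14
Reactants: 23 (E)-4-(3,5-dimethoxystyryl)-1,3-phenylene bis(trifluoromethanesulfonate)
Product: 24 (2S,3S)-2-[2,4-bis(triflyloxy)phenyl]-3-(3,5-dimethoxyphenyl)oxirane
Conditions: L-fructose-derived Shi ketone (0.3 equiv), Oxone (2KHSO5·KHSO4·K2SO4), K2CO3, Bu4NHSO4, MeCN/dimethoxymethane/aq. Na2B4O7 buffer, 0 °C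
Reagents that add atoms: potassium peroxymonosulfate [K+].[O-]S(=O)(=O)OO
Why: Shi asymmetric epoxidation with the same catalyst antipode and the same facial sense as in step 5, setting both oxirane carbons S.

Step 15
Reactants: 20 6-(DBF)-3-methoxy-2-(trimethylsilyl)phenyl trifluoromethanesulfonate; 24 (2S,3S)-2-[2,4-bis(triflyloxy)phenyl]-3-(3,5-dimethoxyphenyl)oxirane
Product: 27 4-[(2R,3R)-7-(DBF)-3-(3,5-dimethoxyphenyl)-4-methoxy-2,3-dihydrobenzofuran-2-yl]-1,3-phenylene bis(trifluoromethanesulfonate), via aryne 25 (not isolated), via oxiranium zwitterion 26 (not isolated)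
Conditions: CsF (4 equiv), 24 (3 equiv), MeCN/toluene, 25 → 50 °C
Reagents that add atoms: none
Why: A second aryne insertion into an oxirane C–O bond, in which the 4'-methoxy group directs the oxirane oxygen to C2', the bis-triflate ring forces ionisation at the dimethoxyphenyl-bearing carbon, C2'' keeps its configuration from step 14 and C3'' is set trans by the same ion-pair collapse as in step 8.

Step 16
Reactants: 27 heptamethyl ether bis-triflate
Product: 28 4-[(2R,3R)-3-(3,5-dihydroxyphenyl)-7-[(2R,3R)-3-(3,5-dihydroxyphenyl)-4-hydroxy-6-[(E)-4-hydroxystyryl]-2,3-dihydrobenzofuran-2-yl]-4-hydroxy-2,3-dihydrobenzofuran-2-yl]-1,3-phenylene bis(trifluoromethanesulfonate)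
Conditions: BBr3 (excess), CH2Cl2, −78 → 0 °C; then MeOH, aq. NaHCO3
Reagents that add atoms: none
Why: Lewis-acid demethylation of the seven aryl methyl ethers by bromide attack on the boron-bound methoxy groups, run while the two inert triflates still keep the C2'' aryl ring electron-poor so that the benzylic C–O bond of the second dihydrobenzofuran should not ionise.

Step 17
Reactants: 28 heptaphenol bis-triflate
Product: 29 4-[(2R,3R)-3-(3,5-dihydroxyphenyl)-7-[(2R,3R)-3-(3,5-dihydroxyphenyl)-4-hydroxy-6-[(E)-4-hydroxystyryl]-2,3-dihydrobenzofuran-2-yl]-4-hydroxy-2,3-dihydrobenzofuran-2-yl]benzene-1,3-diol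
Conditions: Et4NOH (aq., excess), degassed 1,4-dioxane, 25 °C; then aq. NH4Cl
Reagents that add atoms: none
Why: Hydroxide cleaves the two aryl triflates at sulfur at room temperature, a mild basic deprotection that leaves the four stereocentres and the E-alkene untouched.

Compound list
1 | 2-bromoresorcinol | Oc1cccc(O)c1Br | starting material
2 | 3-bromo-2,4-dihydroxybenzaldehyde | O=Cc1ccc(O)c(Br)c1O | intermediate
3 | 2-bromo-4-formyl-3-hydroxyphenyl trifluoromethanesulfonate | O=Cc1ccc(OS(=O)(=O)C(F)(F)F)c(Br)c1O | intermediate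
4 | 3-bromo-2-(tosyloxy)-4-(triflyloxy)benzaldehyde | O=Cc1ccc(OS(=O)(=O)C(F)(F)F)c(Br)c1OS(=O)(=O)c1ccc(C)cc1 | intermediate
5 | diethyl (3,5-dimethoxybenzyl)phosphonate | CCOP(=O)(Cc1cc(OC)cc(OC)c1)OCC | starting material
6 | (E)-2-bromo-6-(3,5-dimethoxystyryl)-3-(triflyloxy)phenyl 4-methylbenzenesulfonate | COc1cc(/C=C/c2ccc(OS(=O)(=O)C(F)(F)F)c(Br)c2OS(=O)(=O)c2ccc(C)cc2)cc(OC)c1 | intermediate
7 | (2S,3S)-2-[3-bromo-2-(tosyloxy)-4-(triflyloxy)phenyl]-3-(3,5-dimethoxyphenyl)oxirane | O1[C@@H](c2ccc(OS(=O)(=O)C(F)(F)F)c(Br)c2OS(=O)(=O)c2ccc(C)cc2)[C@@H]1c1cc(OC)cc(OC)c1 | intermediate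
8 | 3-methoxy-2-(trimethylsilyl)phenyl trifluoromethanesulfonate | COc1cccc(OS(=O)(=O)C(F)(F)F)c1[Si](C)(C)C | starting material
9 | 3-methoxy-5-(4,4,5,5-tetramethyl-1,3,2-dioxaborolan-2-yl)-2-(trimethylsilyl)phenyl trifluoromethanesulfonate | COc1cc(B2OC(C)(C)C(C)(C)O2)cc(OS(=O)(=O)C(F)(F)F)c1[Si](C)(C)C | intermediate
10 | (E)-1-(2-bromovinyl)-4-methoxybenzene | COc1ccc(/C=C/Br)cc1 | starting material
11 | (E)-3-methoxy-5-(4-methoxystyryl)-2-(trimethylsilyl)phenyl trifluoromethanesulfonate | COc1ccc(/C=C/c2cc(OC)c([Si](C)(C)C)c(OS(=O)(=O)C(F)(F)F)c2)cc1 | intermediate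
12 | 3-methoxy-5-[(E)-4-methoxystyryl]benzyne (triple bond between the former C–OTf and C–Si carbons) | COc1ccc(/C=C/C2=CC#CC(OC)=C2)cc1 | intermediate (not isolated)
13 | zwitterion: O-aryl oxiranium of 7 on the aryne carbon meta to OMe, carbanion on the carbon ortho to OMe | COc1ccc(/C=C/c2cc(OC)[c-]c([O+]3[C@@H](c4ccc(OS(=O)(=O)C(F)(F)F)c(Br)c4OS(=O)(=O)c4ccc(C)cc4)[C@@H]3c3cc(OC)cc(OC)c3)c2)cc1 | intermediate (not isolated)
14 | 2-bromo-6-(DBF)-3-(triflyloxy)phenyl 4-methylbenzenesulfonate | COc1ccc(/C=C/c2cc(OC)c3c(c2)O[C@@H](c2ccc(OS(=O)(=O)C(F)(F)F)c(Br)c2OS(=O)(=O)c2ccc(C)cc2)[C@@H]3c2cc(OC)cc(OC)c2)cc1 | intermediate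
15 | 2-bromo-6-(DBF)-3-hydroxyphenyl 4-methylbenzenesulfonate (as its tetraethylammonium phenoxide) | COc1ccc(/C=C/c2cc(OC)c3c(c2)O[C@@H](c2ccc(O)c(Br)c2OS(=O)(=O)c2ccc(C)cc2)[C@@H]3c2cc(OC)cc(OC)c2)cc1 | intermediate (not isolated)
16 | 2-bromo-6-(DBF)-3-methoxyphenyl 4-methylbenzenesulfonate | COc1ccc(/C=C/c2cc(OC)c3c(c2)O[C@@H](c2ccc(OC)c(Br)c2OS(=O)(=O)c2ccc(C)cc2)[C@@H]3c2cc(OC)cc(OC)c2)cc1 | intermediate
17 | 2-bromo-6-(DBF)-3-methoxyphenol | COc1ccc(/C=C/c2cc(OC)c3c(c2)O[C@@H](c2ccc(OC)c(Br)c2O)[C@@H]3c2cc(OC)cc(OC)c2)cc1 | intermediate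
18 | trimethylsilyl ether of 17 | COc1ccc(/C=C/c2cc(OC)c3c(c2)O[C@@H](c2ccc(OC)c(Br)c2O[Si](C)(C)C)[C@@H]3c2cc(OC)cc(OC)c2)cc1 | intermediate (not isolated)
19 | lithium 6-(DBF)-3-methoxy-2-(trimethylsilyl)phenoxide | COc1ccc(/C=C/c2cc(OC)c3c(c2)O[C@@H](c2ccc(OC)c([Si](C)(C)C)c2[O-])[C@@H]3c2cc(OC)cc(OC)c2)cc1.[Li+] | intermediate (not isolated)
20 | 6-(DBF)-3-methoxy-2-(trimethylsilyl)phenyl trifluoromethanesulfonate | COc1ccc(/C=C/c2cc(OC)c3c(c2)O[C@@H](c2ccc(OC)c([Si](C)(C)C)c2OS(=O)(=O)C(F)(F)F)[C@@H]3c2cc(OC)cc(OC)c2)cc1 | intermediate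
21 | 2,4-dihydroxybenzaldehyde | O=Cc1ccc(O)cc1O | starting material
22 | 4-formyl-1,3-phenylene bis(trifluoromethanesulfonate) | O=Cc1ccc(OS(=O)(=O)C(F)(F)F)cc1OS(=O)(=O)C(F)(F)F | intermediate
23 | (E)-4-(3,5-dimethoxystyryl)-1,3-phenylene bis(trifluoromethanesulfonate) | COc1cc(/C=C/c2ccc(OS(=O)(=O)C(F)(F)F)cc2OS(=O)(=O)C(F)(F)F)cc(OC)c1 | intermediate
24 | (2S,3S)-2-[2,4-bis(triflyloxy)phenyl]-3-(3,5-dimethoxyphenyl)oxirane | O1[C@@H](c2ccc(OS(=O)(=O)C(F)(F)F)cc2OS(=O)(=O)C(F)(F)F)[C@@H]1c1cc(OC)cc(OC)c1 | intermediate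
25 | 6-(DBF)-3-methoxybenzyne (triple bond between C2' and C3') | COc1ccc(/C=C/c2cc(OC)c3c(c2)O[C@@H](C2=CC=C(OC)C#C2)[C@@H]3c2cc(OC)cc(OC)c2)cc1 | intermediate (not isolated)
26 | zwitterion: O-aryl oxiranium of 24 on C2', carbanion on C3' | COc1ccc(/C=C/c2cc(OC)c3c(c2)O[C@@H](c2ccc(OC)[c-]c2[O+]2[C@@H](c4ccc(OS(=O)(=O)C(F)(F)F)cc4OS(=O)(=O)C(F)(F)F)[C@@H]2c2cc(OC)cc(OC)c2)[C@@H]3c2cc(OC)cc(OC)c2)cc1 | intermediate (not isolated)
27 | 4-[(2R,3R)-7-(DBF)-3-(3,5-dimethoxyphenyl)-4-methoxy-2,3-dihydrobenzofuran-2-yl]-1,3-phenylene bis(trifluoromethanesulfonate) | COc1ccc(/C=C/c2cc(OC)c3c(c2)O[C@@H](c2ccc(OC)c4c2O[C@@H](c2ccc(OS(=O)(=O)C(F)(F)F)cc2OS(=O)(=O)C(F)(F)F)[C@@H]4c2cc(OC)cc(OC)c2)[C@@H]3c2cc(OC)cc(OC)c2)cc1 | intermediate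
28 | heptaphenol corresponding to 27 (all seven OMe replaced by OH, both triflates kept) | Oc1ccc(/C=C/c2cc(O)c3c(c2)O[C@@H](c2ccc(O)c4c2O[C@@H](c2ccc(OS(=O)(=O)C(F)(F)F)cc2OS(=O)(=O)C(F)(F)F)[C@@H]4c2cc(O)cc(O)c2)[C@@H]3c2cc(O)cc(O)c2)cc1 | intermediate
29 | 4-[(2R,3R)-3-(3,5-dihydroxyphenyl)-7-[(2R,3R)-3-(3,5-dihydroxyphenyl)-4-hydroxy-6-[(E)-4-hydroxystyryl]-2,3-dihydrobenzofuran-2-yl]-4-hydroxy-2,3-dihydrobenzofuran-2-yl]benzene-1,3-diol (CNP0217875.2) | Oc1ccc(/C=C/c2cc(O)c3c(c2)O[C@@H](c2ccc(O)c4c2O[C@@H](c2ccc(O)cc2O)[C@@H]4c2cc(O)cc(O)c2)[C@@H]3c2cc(O)cc(O)c2)cc1 | target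

Total step count: 17. Longest linear sequence: 12 steps (steps 1–5, 8–11, 15–17).

Steps most likely to fail

Step 8. What may go wrong is ionisation of the wrong C–O bond of the oxiranium, or consumption of the aryne by solvent or fluoride before the weakly nucleophilic oxirane oxygen adds. The fallback builds the same ring by two polar substitutions that each invert. It sets out from stilbene 6, which is epoxidised with the D-fructose-derived Shi ketone to the enantiomeric (2R,3R)-2-[3-bromo-2-(tosyloxy)-4-(triflyloxy)phenyl]-3-(3,5-dimethoxyphenyl)oxirane F1. In hexafluoroisopropanol F1 is opened by commercial 4'-O-methylresveratrol F2 in a Friedel–Crafts alkylation at the ring carbon between its two hydroxyls; the electron-poor aryl ring again directs attack to the dimethoxyphenyl-bearing carbon, with inversion, to give the resorcinol alcohol F3. An intramolecular Mitsunobu etherification (PPh3, diisopropyl azodicarboxylate) closes the furan ring with inversion at the carbinol carbon to the trans 4-hydroxy-dihydrobenzofuran F4, and O-methylation (MeI, K2CO3) comes back to the route at 14.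

Step 15. What may go wrong is steric shielding of aryne carbon C2' by the neighbouring dihydrobenzofuranyl group, which could slow or misdirect addition of the bulky oxirane and leave the aryne to side reactions. The fallback sets out from bromophenol 17, which is protected as the methoxymethyl ether F5 (MOMCl, i-Pr2NEt). Bromine–lithium exchange (n-BuLi, −78 °C) gives an aryllithium at C3', and BF3·OEt2-assisted opening of the enantiomeric (2R,3R)-2-[2,4-bis(triflyloxy)phenyl]-3-(3,5-dimethoxyphenyl)oxirane F6 (from 23 with the D-fructose-derived Shi ketone) at the dimethoxyphenyl-bearing carbon, with inversion, gives the alcohol F7. HCl in MeOH removes the acetal to give the phenol alcohol F8, and Mitsunobu ring closure with inversion at the carbinol carbon comes back to the route at 27.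

Step 16. What may go wrong is Lewis-acid-induced heterolysis of the benzylic C2–O bond of the first dihydrobenzofuran, whose C2 aryl ring is electron-rich, followed by capture of the cation by a neighbouring resorcinol ring; demethylation may also stay incomplete. The fallback avoids any Lewis acid. It sets out from 27: Et4NOH in dioxane removes the two triflates to give the bisphenol heptamethyl ether F9, and the seven methyl ethers are then cleaved by SN2 attack of sodium ethanethiolate at the methyl carbons in DMF at 150 °C. Forcing conditions and resubmission would be needed for the second methyl group on each resorcinol ring. This comes back to the route at 29.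

Further compounds
F1 | step 8 | (2R,3R)-2-[3-bromo-2-(tosyloxy)-4-(triflyloxy)phenyl]-3-(3,5-dimethoxyphenyl)oxirane | O1[C@H](c2ccc(OS(=O)(=O)C(F)(F)F)c(Br)c2OS(=O)(=O)c2ccc(C)cc2)[C@H]1c1cc(OC)cc(OC)c1
F2 | step 8 | 4'-O-methylresveratrol, (E)-5-(4-methoxystyryl)benzene-1,3-diol | COc1ccc(/C=C/c2cc(O)cc(O)c2)cc1
F3 | step 8 | resorcinol alcohol from Friedel–Crafts opening of F1 by F2 (carbinol carbon as in F1, new C–aryl carbon inverted) | O[C@H](c1ccc(OS(=O)(=O)C(F)(F)F)c(Br)c1OS(=O)(=O)c1ccc(C)cc1)[C@@H](c1c(O)cc(/C=C/c2ccc(OC)cc2)cc1O)c1cc(OC)cc(OC)c1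
F4 | step 8 | 4-hydroxy analogue of 14 (ring A OMe replaced by OH) | COc1ccc(/C=C/c2cc(O)c3c(c2)O[C@@H](c2ccc(OS(=O)(=O)C(F)(F)F)c(Br)c2OS(=O)(=O)c2ccc(C)cc2)[C@@H]3c2cc(OC)cc(OC)c2)cc1
F5 | step 15 | methoxymethyl ether of 17 | COc1ccc(/C=C/c2cc(OC)c3c(c2)O[C@@H](c2ccc(OC)c(Br)c2OCOC)[C@@H]3c2cc(OC)cc(OC)c2)cc1
F6 | step 15 | (2R,3R)-2-[2,4-bis(triflyloxy)phenyl]-3-(3,5-dimethoxyphenyl)oxirane | O1[C@H](c2ccc(OS(=O)(=O)C(F)(F)F)cc2OS(=O)(=O)C(F)(F)F)[C@H]1c1cc(OC)cc(OC)c1
F7 | step 15 | alcohol from opening of F6 by the C3' aryllithium of F5 | COc1ccc(/C=C/c2cc(OC)c3c(c2)O[C@@H](c2ccc(OC)c([C@H]([C@H](O)c4ccc(OS(=O)(=O)C(F)(F)F)cc4OS(=O)(=O)C(F)(F)F)c4cc(OC)cc(OC)c4)c2OCOC)[C@@H]3c2cc(OC)cc(OC)c2)cc1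
F8 | step 15 | phenol alcohol from F7 after removal of the methoxymethyl group | COc1ccc(/C=C/c2cc(OC)c3c(c2)O[C@@H](c2ccc(OC)c([C@H]([C@H](O)c4ccc(OS(=O)(=O)C(F)(F)F)cc4OS(=O)(=O)C(F)(F)F)c4cc(OC)cc(OC)c4)c2O)[C@@H]3c2cc(OC)cc(OC)c2)cc1
F9 | step 16 | bisphenol heptamethyl ether (27 with both triflates replaced by OH) | COc1ccc(/C=C/c2cc(OC)c3c(c2)O[C@@H](c2ccc(OC)c4c2O[C@@H](c2ccc(O)cc2O)[C@@H]4c2cc(OC)cc(OC)c2)[C@@H]3c2cc(OC)cc(OC)c2)cc1
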